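**Retrosynthetic overview**

1. Target ⇐ its 5,6-di-O-methyl ether (BBr3), so that only aryl O-demethylation follows the stereo-defining step.
2. δ-Lactone (acyl–oxygen bond C1–O2) ⇐ an α-hydroxy ester closing on the neighbouring aroyl ester, as in the presumed chebulic-acid-type biogenesis. The hydroxyl ⇐ α-keto ester by dynamic kinetic asymmetric transfer hydrogenation, which fixes C3 and C4 together.
3. The aryl α-keto ester (an aryl 4-oxalomesaconate, the chain that ring cleavage of a galloyl unit gives in Nature) ⇐ C4–C4a bond between a p-quinone monoketal of a salicylate (aryl cation equivalent) and a 4-oxalomesaconate enolate.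
4. That enolate ⇐ hydroxide opening of dimethyl 2-pyrone-4,6-dicarboxylate (frees exactly the one CO2H of the target) ⇐ dimethyl itaconate + dimethyl oxalate.
5. Ring order: the benzene ring is bought; a 2-pyranone is made (step 2) and opened again (step 3); the dihydroisocoumarin lactone is closed in step 4 and kept.

Assumptions: the biogenesis is taken to be of the chebulic-acid type (C7 chain from a ring-cleaved galloyl unit, α-hydroxy ester, lactonisation on the aroyl carboxyl); methyl 2-hydroxy-4,5-dimethoxybenzoate is taken as a catalogue compound.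

**Route**

Step 1
Reactants: 1 methyl 2-hydroxy-4,5-dimethoxybenzoate
Product: 2 methyl 3,3,4-trimethoxy-6-oxocyclohexa-1,4-diene-1-carboxylate
Conditions: PhI(OAc)2 (1.1 equiv), MeOH, 0 °C; used crude
Reagents that add atoms: methanol, CO
Why: Hypervalent-iodine oxidative dearomatisation of a p-methoxyphenol, in which methanol adds to the phenoxonium ion at the methoxy-bearing para carbon to give the p-quinone monoketal; no stereocentre is formed.

Step 2
Reactants: 3 dimethyl itaconate; 4 dimethyl oxalate
Product: 6 dimethyl 2-oxo-2H-pyran-4,6-dicarboxylate, via Claisen triester 5 (not isolated)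
Conditions: NaOMe (1.1 equiv), MeOH–THF, 0 °C → rt; evaporate; TsOH·H2O (1.3 equiv), PhMe, 90 °C (−MeOH)
Reagents that add atoms: none
Why: Vinylogous (γ-selective) Claisen condensation of the itaconate/mesaconate dienolate with non-enolisable dimethyl oxalate, analogous to the classical oxalate–crotonate condensation, gives the 4-oxalomesaconate enol, whose enol OH then lactonises under acid on the cis ester to the 2-pyranone; this fixes the later E alkene geometry (acid carbon cis to C-4) and creates no stereocentre.

Step 3
Reactants: 6 dimethyl 2-oxo-2H-pyran-4,6-dicarboxylate; 2 methyl 3,3,4-trimethoxy-6-oxocyclohexa-1,4-diene-1-carboxylate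
Product: 9 (2E)-4-[3-hydroxy-5,6-dimethoxy-2-(methoxycarbonyl)phenyl]-6-methoxy-3-(methoxycarbonyl)-5,6-dioxohex-2-enoic acid (racemic at C-4), via ring-opened dilithium enolate 7 (not isolated), via Michael adduct 8 (not isolated)
Conditions: LiOH·H2O (2.0 equiv), THF–H2O 5:1, 0 °C; add 2 (1.1 equiv), 0 °C → rt; AcOH (2.2 equiv), evaporate; CSA (10 mol%), CH2Cl2, 0 °C → rt; used crude
Reagents that add atoms: lithium hydroxide, [Li+].[OH-]
Why: Proposed new method: hydroxide attacks the enol-lactone carbonyl of the pyrone (the most electrophilic acyl group, enolate leaving group, the reaction of 2-pyrone-4,6-dicarboxylate hydrolase) to give a carboxylate–enolate whose α-carbon adds in a Michael reaction to the ketone- and ester-activated β-carbon of the quinone monoketal, after which acid expels methanol and aromatises, the closest known chemistry being Michael addition/aromatisation of malonates and β-keto esters on quinone monoketals (formal α-arylation); C-4 is formed racemic and stays labile through the conjugated enol, and the methoxy group left ortho to the new bond blocks the benzofuran-forming hemiketal that a free quinone would give.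

Step 4
Reactants: 9 (2E)-4-[3-hydroxy-5,6-dimethoxy-2-(methoxycarbonyl)phenyl]-6-methoxy-3-(methoxycarbonyl)-5,6-dioxohex-2-enoic acid
Product: 11 (2E)-3-[(3S,4R)-8-hydroxy-5,6-dimethoxy-3-(methoxycarbonyl)-1-oxo-3,4-dihydro-1H-isochromen-4-yl]-4-methoxy-4-oxobut-2-enoic acid, via hydroxy ester 10 (not isolated)
Conditions: RuCl(p-cymene)(TsDPEN) (3 mol%, the enantiomer that gives the (3S,4R)-lactone), HCO2H–Et3N (5:2), DMF, 30 °C; then 60 °C
Reagents that add atoms: none
Why: Noyori–Ikariya asymmetric transfer hydrogenation run as a dynamic kinetic resolution of a β-stereogenic α-keto ester: C-4 racemises through the enol while the catalyst reduces the (4R)-epimer (Felkin–Anh-matched, aryl anti to the incoming hydride) to the (S)-carbinol, and this hydroxyl then closes the δ-lactone by transesterification on the hydrogen-bonded salicylate ester (the side-chain acid is a carboxylate in the buffer and deactivates the neighbouring conjugated ester), giving the 3,4-trans lactone with 3S,4R.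

Step 5
Reactants: 11 (2E)-3-[(3S,4R)-8-hydroxy-5,6-dimethoxy-3-(methoxycarbonyl)-1-oxo-3,4-dihydro-1H-isochromen-4-yl]-4-methoxy-4-oxobut-2-enoic acid
Product: 12 (2E)-4-methoxy-4-oxo-3-[(3S,4R)-5,6,8-trihydroxy-3-(methoxycarbonyl)-1-oxo-3,4-dihydro-1H-isochromen-4-yl]but-2-enoic acid (CNP0546035.1)
Conditions: BBr3 (6 equiv), CH2Cl2, −78 → −10 °C; then H2O, aq. Na2S2O4 work-up under Ar
Reagents that add atoms: none
Why: Lewis-acid-mediated SN2 demethylation by boron tribromide cleaves the two vicinal aryl methyl ethers much faster than the alkyl esters or the lactone at low temperature, and the acidic, non-enolising conditions leave C-3, C-4 and the alkene untouched.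

**Compound list**

1 | methyl 2-hydroxy-4,5-dimethoxybenzoate | COC(=O)c1cc(OC)c(OC)cc1O | starting material
2 | methyl 3,3,4-trimethoxy-6-oxocyclohexa-1,4-diene-1-carboxylate | COC(=O)C1=CC(OC)(OC)C(OC)=CC1=O | intermediate
3 | dimethyl itaconate (dimethyl 2-methylidenebutanedioate) | C=C(CC(=O)OC)C(=O)OC | starting material
4 | dimethyl oxalate | COC(=O)C(=O)OC | starting material
5 | trimethyl (1E)-4-oxobut-1-ene-1,2,4-tricarboxylate (trimethyl 4-oxalomesaconate; formed as its sodium enolate) | COC(=O)C(=O)C/C(C(=O)OC)=C\C(=O)OC | intermediate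
6 | dimethyl 2-oxo-2H-pyran-4,6-dicarboxylate | COC(=O)C1=CC(C(=O)OC)=CC(=O)O1 | intermediate
7 | (2E)-6-methoxy-3-(methoxycarbonyl)-5,6-dioxohex-2-enoic acid (present as its dilithium carboxylate–enolate) | COC(=O)C(=O)C/C(C(=O)OC)=C\C(=O)O | intermediate
8 | (2E)-6-methoxy-3-(methoxycarbonyl)-5,6-dioxo-4-[2,2,3-trimethoxy-6-(methoxycarbonyl)-5-oxocyclohex-3-en-1-yl]hex-2-enoic acid (stereoisomer and tautomer mixture) | COC(=O)C(=O)C(C1C(C(=O)OC)C(=O)C=C(OC)C1(OC)OC)/C(C(=O)OC)=C\C(=O)O | intermediate
9 | (2E)-4-[3-hydroxy-5,6-dimethoxy-2-(methoxycarbonyl)phenyl]-6-methoxy-3-(methoxycarbonyl)-5,6-dioxohex-2-enoic acid (racemic, C-4 labile) | COC(=O)C(=O)C(c1c(OC)c(OC)cc(O)c1C(=O)OC)/C(C(=O)OC)=C\C(=O)O | intermediate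
10 | (2E,4R,5S)-5-hydroxy-4-[3-hydroxy-5,6-dimethoxy-2-(methoxycarbonyl)phenyl]-6-methoxy-3-(methoxycarbonyl)-6-oxohex-2-enoic acid | COC(=O)/C(=C/C(=O)O)[C@@H](c1c(OC)c(OC)cc(O)c1C(=O)OC)[C@H](O)C(=O)OC | intermediate
11 | (2E)-3-[(3S,4R)-8-hydroxy-5,6-dimethoxy-3-(methoxycarbonyl)-1-oxo-3,4-dihydro-1H-isochromen-4-yl]-4-methoxy-4-oxobut-2-enoic acid | COC(=O)/C(=C/C(=O)O)[C@H]1c2c(OC)c(OC)cc(O)c2C(=O)O[C@@H]1C(=O)OC | intermediate
12 | (2E)-4-methoxy-4-oxo-3-[(3S,4R)-5,6,8-trihydroxy-3-(methoxycarbonyl)-1-oxo-3,4-dihydro-1H-isochromen-4-yl]but-2-enoic acid | COC(=O)/C(=C/C(=O)O)[C@H]1c2c(O)c(O)cc(O)c2C(=O)O[C@@H]1C(=O)OC | target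

**Step count and risks**

Total: 5 steps. Longest linear sequence: 4 steps (3 + 4 → 6 → 9 → 11 → 12; the branch 1 → 2 joins at step 3).

The step most likely to fail is step 4. The sense of induction of the catalyst on this α-keto ester is not assigned in advance and must be checked on the first run. The enol of 9 may ketonise to the α,β-unsaturated isomer with loss of C-4. The new hydroxyl may also close on the side-chain ester (γ-lactone) or on the free acid (dihydropyranone) instead of the aroyl ester. The fallback gives up catalyst control and sets out from 9. Reduction with NaBH4 in THF–MeOH at −78 °C under Felkin–Anh control gives the racemic hydroxy ester, that is 10 together with its mirror image, the (2E,4S,5R)-hydroxy ester F1. Warming in Et3N–DMF at 60 °C closes the racemic trans-lactone, that is 11 together with the (3R,4S)-lactone F2. Preparative chiral SFC separates the two, and the route is rejoined at 11.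

Second is step 3. The Michael addition forms a bond between a secondary carbanion and a carbon next to the quaternary ketal. O-attack, or hydroxide attack on a methyl ester instead of the pyrone carbonyl, are the other ways it can go wrong. The fallback replaces conjugate addition by cross-coupling and sets out from 2. HBr (33% in AcOH, CH2Cl2, 0 °C) adds bromide to the same β-carbon and aromatises to methyl 2-bromo-6-hydroxy-3,4-dimethoxybenzoate F3. The enolate 7, made from 6 with CsOH·H2O (2 equiv), is then C-arylated with F3 in a copper-catalysed Hurtley-type coupling (CuI, 2-picolinic acid, Cs2CO3, dioxane, 70 °C; then AcOH), which rejoins the route at 9.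

Third is step 2. The Claisen condensation may acylate the α-carbon of the dienolate instead of the γ-carbon, and itaconate may oligomerise under methoxide. The fallback builds the same chain by umpolung and sets out from 3. An NHC-catalysed Stetter addition of methyl glyoxylate to 3 (thiazolium salt, Et3N, THF) gives trimethyl 4-oxobutane-1,2,4-tricarboxylate F4. TsOH in refluxing toluene closes the enol lactone dimethyl 2-oxo-3,4-dihydro-2H-pyran-4,6-dicarboxylate F5. DDQ (benzene, 80 °C) dehydrogenates it to the pyranone, and the route is rejoined at 6.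

**Further compounds**

F1 | step 4 | (2E,4S,5R)-5-hydroxy-4-[3-hydroxy-5,6-dimethoxy-2-(methoxycarbonyl)phenyl]-6-methoxy-3-(methoxycarbonyl)-6-oxohex-2-enoic acid | COC(=O)/C(=C/C(=O)O)[C@H](c1c(OC)c(OC)cc(O)c1C(=O)OC)[C@@H](O)C(=O)OC
F2 | step 4 | (2E)-3-[(3R,4S)-8-hydroxy-5,6-dimethoxy-3-(methoxycarbonyl)-1-oxo-3,4-dihydro-1H-isochromen-4-yl]-4-methoxy-4-oxobut-2-enoic acid | COC(=O)/C(=C/C(=O)O)[C@@H]1c2c(OC)c(OC)cc(O)c2C(=O)O[C@H]1C(=O)OC
F3 | step 3 | methyl 2-bromo-6-hydroxy-3,4-dimethoxybenzoate | COC(=O)c1c(O)cc(OC)c(OC)c1Br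
F4 | step 2 | trimethyl 4-oxobutane-1,2,4-tricarboxylate | COC(=O)C(=O)CC(CC(=O)OC)C(=O)OC
F5 | step 2 | dimethyl 2-oxo-3,4-dihydro-2H-pyran-4,6-dicarboxylate | COC(=O)C1=CC(C(=O)OC)CC(=O)O1
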